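**Retrosynthetic overview**

1. Disconnections: (i) the C6–acyl bond (late C‑acylation of a cyclic 1,3‑dione with (S)‑2‑methylbutanoic acid); (ii) the dihydropyran O1–C2 and C4–C3 bonds (hetero‑Diels–Alder reaction of an o‑quinone methide with the C4=C5 alkene of (−)‑β‑caryophyllene, as in the presumed biosynthesis); (iii) the six‑membered carbocycle, which comes from a cyclobutenone by two‑carbon ring expansion with an ynol ether.
2. Enabling feature: C8 of the carbocycle is a quaternary CMe2 carbon between C7=O and C8a–O. As the terminus of a dienylketene 6π‑electrocyclisation it stops the ring expansion at the cyclohexa‑2,4‑dienone (no phenol can form). The C8a(O)=C4a–C4H2 unit shared by carbocycle and pyran is the retron of the o‑quinone methide cycloaddition.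
3. Ring order: cyclobutenone (steps 1–3); in the key step four‑membered ring → six‑membered carbocycle, then the dihydropyran; the cyclobutane and nine‑membered ring arrive with caryophyllene.
4. Stereochemistry: C1/C9 from caryophyllene; C4/C5 in the cycloaddition; the acyl stereocentre from (S)‑2‑methylbutanoic acid.

Key step: step 5

Remark: names use chromene numbering for the pyran/carbocycle (O1, C2, C3, C4, C4a, C5–C8, C8a) and caryophyllene numbering for the terpene (C1 and C9 cyclobutane methines, C4 methyl‑bearing, C5 olefinic CH, C8 methylidene carbon). The C4(S)/C5(R) centres of the target correspond to addition on the face of the C4=C5 bond opposite to the one epoxidised in natural (−)‑caryophyllene oxide, i.e. the face exposed in the ββ conformer.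

**Step 1**
Reactants: 1 isobutyryl chloride; 2 ethoxyacetylene
Product: 4 3‑ethoxy‑4,4‑dimethylcyclobut‑2‑en‑1‑one, via dimethylketene 3 (not isolated)
Conditions: Et3N, Et2O, 0 °C → reflux
Reagents that add atoms: none
Why: Dehydrochlorination should give dimethylketene, which undergoes the regioselective thermal ketene–ynol ether [2+2] cycloaddition (β‑carbon of the ynol ether to the ketene carbonyl carbon) to the 3‑alkoxycyclobutenone; no stereocentre is formed.

**Step 2**
Reactants: 4 3‑ethoxy‑4,4‑dimethylcyclobut‑2‑en‑1‑one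
Product: 5 3‑hydroxy‑4,4‑dimethylcyclobut‑2‑en‑1‑one (enol form of 2,2‑dimethylcyclobutane‑1,3‑dione)
Conditions: 1 M aq. HCl, THF, rt
Reagents that add atoms: water, O
Why: Acid‑catalysed hydrolysis of a vinylogous ester (water adds at C3, ethanol leaves) should give the enolised dione, and the acidic medium avoids base‑induced cleavage of the strained 1,3‑dione.

**Step 3**
Reactants: 5 3‑hydroxy‑4,4‑dimethylcyclobut‑2‑en‑1‑one
Product: 6 4,4‑dimethyl‑3‑[(triisopropylsilyl)oxy]cyclobut‑2‑en‑1‑one
Conditions: TIPSCl, Et3N, CH2Cl2, 0 °C → rt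
Reagents that add atoms: triisopropylsilyl chloride, CC(C)[Si](Cl)(C(C)C)C(C)C
Why: O‑Silylation of the vinylogous acid can give only one silyl enol ether (the two oxygens are equivalent by symmetry), and the bulky TIPS vinylogous ester should survive heating yet be cleaved by fluoride.

**Step 4**
Reactants: 2 ethoxyacetylene
Product: 9 3‑ethoxyprop‑2‑yn‑1‑yl acetate, via lithium ethoxyacetylide 7 (not isolated), via lithium 3‑ethoxyprop‑2‑yn‑1‑olate 8 (not isolated)
Conditions: n‑BuLi, THF, −78 °C; (CH2O)n, −78 °C → rt; Ac2O, 0 °C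
Reagents that add atoms: formaldehyde (as paraformaldehyde), C=O; acetic anhydride, CC(=O)OC(C)=O
Why: Acetylide addition to formaldehyde followed by acylation of the lithium alkoxide in the same flask should give the propargylic acetate without isolating the acid‑sensitive 3‑alkoxypropargyl alcohol.

**Step 5**
Reactants: 6 4,4‑dimethyl‑3‑[(triisopropylsilyl)oxy]cyclobut‑2‑en‑1‑one; 9 3‑ethoxyprop‑2‑yn‑1‑yl acetate; 10 (−)‑β‑caryophyllene
Product: 16 (4S,5R) cycloadduct, 5‑ethoxy‑8,8‑dimethyl‑3,4‑dihydro‑2H‑chromen‑7(8H)‑one fused through O1–C2(CH3)–C3(H) to C4–C5 of the caryophyllane, via vinylketene 11 (not isolated), via 4‑alkenylcyclobutenone 12 (not isolated), via dienylketene 13 (not isolated), via silyloxy dienone 14 (not isolated), via o‑quinone methide 15 (not isolated)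
Conditions: 9 (1.5 equiv), 10 (3 equiv), PhMe, 80 °C then 110 °C (sealed tube); then 0 °C, TBAF (1.1 equiv, THF, slow addition), → rt
Reagents that add atoms: none
Why: Heating opens 6 by 4π‑electrocyclic ring opening to vinylketene 11, which adds ynol ether 9 in a regioselective [2+2] (nucleophilic alkyne carbon to the ketene C=O carbon) to give 4‑alkenylcyclobutenone 12; a second 4π opening gives dienylketene 13, and its 6π‑electrocyclic closure onto the Me2C= terminus expands the four‑membered ring of 12 by two carbons to the six‑membered dienone 14, which cannot aromatise because that terminus is quaternary. The closest known reaction type is the Danheiser cyclobutenone/alkoxyalkyne annulation together with the thermal closure of dienylketenes to 6,6‑disubstituted cyclohexa‑2,4‑dienones; fluoride then cleaves the silyl dienol ether and the dienolate expels acetate by vinylogous 1,6‑elimination (fluoride‑triggered quinone methide generation) to give 15, which 10 traps in an inverse‑electron‑demand hetero‑Diels–Alder reaction that copies the presumed biosynthesis. Ring closures: the carbocycle by thermal disrotatory 6π electrocyclisation (bond between the ketene carbon and CMe2), the dihydropyran by a concerted, asynchronous suprafacial [4+2] (O–C4 and CH2–C5 bonds of the terpene). Stereocentres: the E geometry of the C4=C5 alkene fixes the trans relation of the C4 methyl and the C5 hydrogen, and the absolute sense follows from the (1R,9S) cyclobutane of 10 through the alkene face that is open in the reacting ring conformer. Selectivity needed: heterodiene regiochemistry is secured because in 15 only the C=O next to CMe2 is conjugated with the methylene (the other flank is the ethyl enol ether), site selectivity by the strain of the trans‑trisubstituted alkene over the exocyclic methylene, and orientation by bonding of oxygen to the more substituted alkene carbon. Facial selectivity is not enforced by the substrate: 16 is the adduct on the face exposed in the ββ conformer, the conformers interconvert faster than they react, so the C4/C5 bis‑epimer is expected alongside and is to be removed by chromatography (AgNO3‑impregnated silica).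

**Step 6**
Reactants: 16 (4S,5R) cycloadduct, ethyl enol ether
Product: 17 5‑hydroxy analogue of 16 (enolised 1,3‑dione: C5–OH, C6–H, C7=O)
Conditions: 2 M aq. NaOH, 1,4‑dioxane, 80 °C; then 1 M HCl to pH 4
Reagents that add atoms: sodium hydroxide, [Na+].[OH-]
Why: Saponification of the vinylogous ethyl ester by addition–elimination is expected at the unhindered C5 and not at C8a, which is flanked by CMe2 and a tetrasubstituted alkene and would have to expel a tethered tertiary alkoxide; the vinylogous carboxylate formed is inert to further attack and no stereocentre is touched.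

**Step 7**
Reactants: 17 5‑hydroxy analogue of 16; 18 (S)‑2‑methylbutanoic acid
Product: 20 target, 5‑hydroxy‑8,8‑dimethyl‑6‑[(2S)‑2‑methylbutanoyl] derivative, via enol ester 19 (not isolated)
Conditions: DCC, DMAP, CH2Cl2, 0 °C → rt
Reagents that add atoms: none
Why: Carbodiimide O‑acylation of the cyclic 1,3‑dione followed by DMAP‑mediated 1,3‑O→C acyl migration (Steglich‑type acylation/acyl transfer, the standard access to 2‑acylcyclohexane‑1,3‑diones) should place the acyl group on C6, the only nucleophilic ring carbon, with the hydrogen‑bonded enolised β‑triketone as the sink; the (S) centre comes from 18, and low temperature without stronger base limits its epimerisation.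

**Compound list**

1 | isobutyryl chloride | CC(C)C(Cl)=O | starting material
2 | ethoxyacetylene (ethoxyethyne) | CCOC#C | starting material
3 | dimethylketene | CC(C)=C=O | intermediate
4 | 3‑ethoxy‑4,4‑dimethylcyclobut‑2‑en‑1‑one | CCOC1=CC(=O)C1(C)C | intermediate
5 | 3‑hydroxy‑4,4‑dimethylcyclobut‑2‑en‑1‑one | OC1=CC(=O)C1(C)C | intermediate
6 | 4,4‑dimethyl‑3‑[(triisopropylsilyl)oxy]cyclobut‑2‑en‑1‑one | CC(C)[Si](OC1=CC(=O)C1(C)C)(C(C)C)C(C)C | intermediate
7 | lithium ethoxyacetylide | CCOC#C[Li] | intermediate
8 | lithium 3‑ethoxyprop‑2‑yn‑1‑olate | CCOC#CC[O-].[Li+] | intermediate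
9 | 3‑ethoxyprop‑2‑yn‑1‑yl acetate | CCOC#CCOC(C)=O | intermediate
10 | (−)‑β‑caryophyllene (1R,9S,4E) | C/C1=C\CCC(=C)[C@H]2CC(C)(C)[C@@H]2CC1 | starting material
11 | 4‑methyl‑3‑[(triisopropylsilyl)oxy]penta‑1,3‑dien‑1‑one (vinylketene) | CC(C)=C(O[Si](C(C)C)(C(C)C)C(C)C)C=C=O | intermediate
12 | (2‑ethoxy‑3‑{2‑methyl‑1‑[(triisopropylsilyl)oxy]prop‑1‑en‑1‑yl}‑4‑oxocyclobut‑1‑en‑1‑yl)methyl acetate (racemic) | CCOC1=C(COC(C)=O)C(=O)C1C(O[Si](C(C)C)(C(C)C)C(C)C)=C(C)C | intermediate
13 | (3E)‑2‑(acetoxymethyl)‑3‑ethoxy‑6‑methyl‑5‑[(triisopropylsilyl)oxy]hepta‑1,3,5‑trien‑1‑one (dienylketene) | O=C=C(COC(C)=O)/C(OCC)=C\C(O[Si](C(C)C)(C(C)C)C(C)C)=C(C)C | intermediate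
14 | {2‑ethoxy‑5,5‑dimethyl‑6‑oxo‑4‑[(triisopropylsilyl)oxy]cyclohexa‑1,3‑dien‑1‑yl}methyl acetate | CCOC1=C(COC(C)=O)C(=O)C(C)(C)C(O[Si](C(C)C)(C(C)C)C(C)C)=C1 | intermediate
15 | 5‑ethoxy‑2,2‑dimethyl‑6‑methylidenecyclohex‑4‑ene‑1,3‑dione (o‑quinone methide) | CCOC1=CC(=O)C(C)(C)C(=O)C1=C | intermediate
16 | (4S,5R) cycloadduct: 5‑ethoxy‑8,8‑dimethyl‑3,4‑dihydro‑2H‑chromen‑7(8H)‑one fused at O1–C2(CH3)–C3(H) to C4–C5 of the caryophyllane (trans‑fused; 1R,9S; 8‑methylidene) | C=C1CC[C@@H]2CC3=C(O[C@@]2(C)CC[C@@H]2[C@@H]1CC2(C)C)C(C)(C)C(=O)C=C3OCC | intermediate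
17 | 5‑hydroxy analogue of 16 (enolised 1,3‑dione) | C=C1CC[C@@H]2CC3=C(O[C@@]2(C)CC[C@@H]2[C@@H]1CC2(C)C)C(C)(C)C(=O)C=C3O | intermediate
18 | (S)‑2‑methylbutanoic acid | CC[C@H](C)C(=O)O | starting material
19 | C5 enol (S)‑2‑methylbutanoate of 17 | C=C1CC[C@@H]2CC3=C(O[C@@]2(C)CC[C@@H]2[C@@H]1CC2(C)C)C(C)(C)C(=O)C=C3OC(=O)[C@@H](C)CC | intermediate
20 | target: 5‑hydroxy‑8,8‑dimethyl‑6‑[(2S)‑2‑methylbutanoyl] cycloadduct | C=C1CC[C@@H]2CC3=C(O[C@@]2(C)CC[C@@H]2[C@@H]1CC2(C)C)C(C)(C)C(=O)C(C(=O)[C@@H](C)CC)=C3O | target

**Step count and risks**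

Total step count: 7. Longest linear sequence: 6 steps (steps 1, 2, 3, 5, 6, 7).

Steps most likely to fail:

Step 5. The o‑quinone methide is released in the same flask as the enolate that precedes it, so Michael capture or dimerisation may outrun the cycloaddition. The silyl group or the acetate may also be lost already during the thermal stage. The cycloaddition has no enforced facial control, so the needed ββ‑face adduct may be the minor diastereomer. The fallback sets out from 6 and separates the ring expansion from the quinone methide chemistry. Heating 6 with ethoxyacetylene 2 alone (same annulation) should give 3‑ethoxy‑6,6‑dimethyl‑5‑[(triisopropylsilyl)oxy]cyclohexa‑2,4‑dien‑1‑one F1. Desilylation (TBAF buffered with AcOH, THF, 0 °C) should give the symmetrical vinylogous acid 3‑ethoxy‑5‑hydroxy‑6,6‑dimethylcyclohexa‑2,4‑dien‑1‑one F2. A three‑component Knoevenagel/hetero‑Diels–Alder reaction of F2 (added slowly), paraformaldehyde and 10 (cat. ethylenediammonium diacetate, dioxane, 60–80 °C) generates the same o‑quinone methide 15 at low stationary concentration under nearly neutral conditions. The route is rejoined at 16; the diastereomers are separated as before.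

Step 6. Hydroxide may also attack C8a and open the cyclic vinylogous ester, or the doubly donor‑substituted dienone may resist saponification so that forcing conditions erode the material. The fallback sets out from 6 and replaces the ethyl group by a fluoride‑cleavable 2‑(trimethylsilyl)ethyl group. 2‑(Trimethylsilyl)ethanol, KH and trichloroethylene should give the dichlorovinyl ether (E)‑[2‑(1,2‑dichloroethenyloxy)ethyl]trimethylsilane F3. n‑BuLi (2.2 equiv), then paraformaldehyde and Ac2O as in step 4, should give 3‑[2‑(trimethylsilyl)ethoxy]prop‑2‑yn‑1‑yl acetate F4. The conditions of step 5 with 6, F4 and 10 should give the 5‑[2‑(trimethylsilyl)ethoxy] analogue of 16, F5. Excess TBAF (THF, rt → 40 °C) then fragments the silylethyl group without any attack on ring carbons, and the route is rejoined at 17.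

Step 7. Acyl transfer may stop at the O‑acyl stage on the hindered, electron‑rich dione, and long exposure to DMAP may epimerise the acyl α‑centre through a ketene. The fallback sets out from 6 and installs the acyl group before the terpene is attached. Annulation of 6 with commercial 1‑ethoxyprop‑1‑yne should give 3‑ethoxy‑2,6,6‑trimethyl‑5‑[(triisopropylsilyl)oxy]cyclohexa‑2,4‑dien‑1‑one F6. Hydrolysis of both enol ethers (1 M HCl, THF, 40 °C) should give 3,5‑dihydroxy‑2,6,6‑trimethylcyclohexa‑2,4‑dien‑1‑one F7. C‑Acylation with 18 at the unsubstituted ring carbon (DCC/DMAP, or enol ester then cyanide‑catalysed rearrangement, which this terpene‑free substrate tolerates and where enantiopurity can be checked) should give the acyl triketone 3,5‑dihydroxy‑4,6,6‑trimethyl‑2‑[(2S)‑2‑methylbutanoyl]cyclohexa‑2,4‑dien‑1‑one F8. Oxidation of F8 (TEMPO, Ag2O, PhMe, rt) in the presence of 10 generates the acylated o‑quinone methide 5‑hydroxy‑2,2‑dimethyl‑6‑methylidene‑4‑[(2S)‑2‑methylbutanoyl]cyclohex‑4‑ene‑1,3‑dione F9 from the ring C‑methyl group, and its hetero‑Diels–Alder reaction with 10 arrives directly at 20.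

**Further compounds**

F1 | step 5 | 3‑ethoxy‑6,6‑dimethyl‑5‑[(triisopropylsilyl)oxy]cyclohexa‑2,4‑dien‑1‑one | CCOC1=CC(=O)C(C)(C)C(O[Si](C(C)C)(C(C)C)C(C)C)=C1
F2 | step 5 | 3‑ethoxy‑5‑hydroxy‑6,6‑dimethylcyclohexa‑2,4‑dien‑1‑one | CCOC1=CC(=O)C(C)(C)C(O)=C1
F3 | step 6 | (E)‑[2‑(1,2‑dichloroethenyloxy)ethyl]trimethylsilane | C[Si](C)(C)CCO/C(Cl)=C\Cl
F4 | step 6 | 3‑[2‑(trimethylsilyl)ethoxy]prop‑2‑yn‑1‑yl acetate | C[Si](C)(C)CCOC#CCOC(C)=O
F5 | step 6 | 5‑[2‑(trimethylsilyl)ethoxy] analogue of 16 | C=C1CC[C@@H]2CC3=C(O[C@@]2(C)CC[C@@H]2[C@@H]1CC2(C)C)C(C)(C)C(=O)C=C3OCC[Si](C)(C)C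
F6 | step 7 | 3‑ethoxy‑2,6,6‑trimethyl‑5‑[(triisopropylsilyl)oxy]cyclohexa‑2,4‑dien‑1‑one | CCOC1=C(C)C(=O)C(C)(C)C(O[Si](C(C)C)(C(C)C)C(C)C)=C1
F7 | step 7 | 3,5‑dihydroxy‑2,6,6‑trimethylcyclohexa‑2,4‑dien‑1‑one | CC1=C(O)C=C(O)C(C)(C)C1=O
F8 | step 7 | 3,5‑dihydroxy‑4,6,6‑trimethyl‑2‑[(2S)‑2‑methylbutanoyl]cyclohexa‑2,4‑dien‑1‑one | CC[C@H](C)C(=O)C1=C(O)C(C)=C(O)C(C)(C)C1=O
F9 | step 7 | 5‑hydroxy‑2,2‑dimethyl‑6‑methylidene‑4‑[(2S)‑2‑methylbutanoyl]cyclohex‑4‑ene‑1,3‑dione | CC[C@H](C)C(=O)C1=C(O)C(=C)C(=O)C(C)(C)C1=O
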